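**Plan**

- Ring labels: the flavan unit is rings A (resorcinol), C (pyran: O1, C2, C3, C4) and B (pyrogallol); the dihydroflavonol unit is rings D, F and E, and ring E carries the flavan C4 at its C2′.
- Cuts: O1–C2 and C3–C4 of ring C (oxa-[4+2] addition), C3–O (made from C3–B), C4–C4a (ortho-hydroxyalkylation of a resorcinol monoether), and C4–C2′ (a formyl group put on ring E). Rings D, F and E are bought as (+)-dihydrorobinetin.
- Forward order: protect dihydrorobinetin, formylate ring E, attach ring A at the formyl carbon, close ring C onto a styrenyl boronate that carries ring B, oxidise C–B to C–OH, then hydrogenolyse all benzyl groups.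
- Enabling feature: O1 is ortho to C4a and C4 is doubly benzylic (rings A and E), so O1=C8a–C4a=C4 is an ortho-quinone methide, and C2 is benzylic to ring B. The ring-C pattern (2,4-cis diaryl, 3-substituent trans to both, all equatorial) is the endo adduct of that oxadiene with an (E)-styrene.
- Stereochemistry: C2 and C3 of ring F come from natural (2R,3R)-dihydrorobinetin and are never enolised. C4 of ring C is set by a chiral Brønsted acid in the key step, C2 and C3 by endo approach and (E)-alkene geometry, and the C3 hydroxyl by stereoretentive C–B oxidation.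

Key step: step 6

Assumption: (+)-dihydrorobinetin 1, the (2R,3R)-dihydroflavonol that supplies rings D, F and E with the required configuration, is taken as a purchasable natural product.

**Route**

Step 1
Reactants: 1 (+)-dihydrorobinetin
Product: 2 tetra-O-benzyl dihydrorobinetin (3-OH free)
Conditions: BnBr (4.4 equiv), K2CO3, DMF, rt, argon
Reagents that add atoms: benzyl bromide BrCc1ccccc1
Why: Williamson etherification in which K2CO3 ionises only the four phenols (7, 3′, 4′, 5′), so the secondary 3-OH should stay free and the mild base should not open ring F; no stereocentre is touched.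

Step 2
Reactants: 2 tetra-O-benzyl dihydrorobinetin
Product: 3 3-O-benzyloxycarbonyl tetra-O-benzyl dihydrorobinetin
Conditions: CbzCl, DMAP (cat.), pyridine, CH2Cl2, 0 °C
Reagents that add atoms: benzyl chloroformate O=C(Cl)OCc1ccccc1
Why: DMAP-catalysed acylation with a chloroformate; the carbonate stops the 3-oxygen from adding to the quinone methide of step 6, is installed without an enolising base, and leaves with the benzyl ethers in step 8.

Step 3
Reactants: 3 3-O-benzyloxycarbonyl tetra-O-benzyl dihydrorobinetin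
Product: 4 ring-E 2′-aldehyde
Conditions: Cl2CHOMe (3 equiv), AgOSO2CF3 (3 equiv), CH2Cl2, −78 °C; then H2O
Reagents that add atoms: dichloromethyl methyl ether COC(Cl)Cl; water O
Why: Rieche formylation (electrophilic aromatic substitution) in its silver triflate variant, which avoids TiCl4 and should spare the benzyl ethers; ring E (three ether donors, no acceptor) is the most nucleophilic arene, ring D is deactivated by the conjugated ketone, and the free ring-E positions 2′ and 6′ are equivalent.

Step 4
Reactants: 4 ring-E 2′-aldehyde; 5 3-(benzyloxy)phenol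
Product: 7 ortho-hydroxybenzhydrol (both carbinol epimers), via benzodioxaborin 6 (not isolated)
Conditions: PhB(OH)2 (1.2 equiv), EtCO2H (cat.), toluene, reflux, water separator; then 30% H2O2, THF, 0 °C
Reagents that add atoms: none
Why: Boron-templated ortho-hydroxyalkylation of a phenol by an aldehyde, in which the aryloxy(phenyl)boron species delivers the aldehyde to the carbon ortho to the hydroxyl (C6 of 5, para to OBn and less hindered than C2); this forms C4–C4a with the ring-A oxygen pattern, and the new carbinol centre may be either epimer because it becomes planar in step 6.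

Step 5
Reactants: 8 3,4,5-tris(benzyloxy)benzaldehyde; 9 bis(pinacolatoboryl)methane
Product: 10 (E)-styrenyl pinacol boronate of ring B
Conditions: lithium 2,2,6,6-tetramethylpiperidide, THF, 0 °C; then 8, −78 °C to rt; H2O
Reagents that add atoms: none
Why: Boron-Wittig olefination, in which the lithiated gem-diboronate adds to the aldehyde and syn-eliminates a boron–oxygen unit, which should give the (E)-alkenyl boronate carrying ring B, C2 and C3.

Step 6
Reactants: 7 ortho-hydroxybenzhydrol; 10 (E)-styrenyl pinacol boronate of ring B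
Product: 12 all-trans 3-boryl flavan on ring E, via ortho-quinone methide 11 (not isolated)
Conditions: 3,3′-bis(2,4,6-triisopropylphenyl)-1,1′-binaphthyl-2,2′-diyl N-triflylphosphoramide (10 mol%, enantiomer chosen for the required C4 configuration), 10 (3 equiv), slow addition of 7, 5 Å molecular sieves, CH2Cl2, −40 to −10 °C
Reagents that add atoms: none
Why: Proposed new method: the N-triflylphosphoramide ionises carbinol 7 to the hydrogen-bonded ortho-quinone methide 11, the boron-bearing carbon of 10 (the styrene β-carbon, the only position that leaves a benzylic, β-boryl-stabilised cation at C2) attacks the methide carbon C4, and phenolic O1 then collapses on C2, so O1–C2 is the ring-closing bond of an asynchronous inverse-demand oxa-[4+2] addition. The closest known reaction type is the chiral N-triflylphosphoramide-catalysed [4+2] addition of ortho-quinone methides from 2-hydroxybenzhydrols to simple styrenes, which gives 2,4-cis-flavans; new here is an alkenyl pinacol boronate as the 2π partner with boron kept at C3 (alkenyl boronates are established dienophiles in all-carbon Diels–Alder reactions, and 3-boryl flavans are the intermediates of flav-2-ene hydroboration). Ring C closes as a six-membered ring from the oxadiene O1=C8a–C4a=C4 and the alkene C3=C2 (4π + 2π; in the stepwise limit a phenol-to-cation collapse). C4 is set by the catalyst, whose chiral anion is bound at the quinone methide oxygen and should block one face of C4 (rotation about C4–C2′ exchanges the two ortho groups of ring E between the faces, so substrate bias should be small; the sense of induction is to be established in a model run); C2 becomes cis to the C4 aryl by endo placement of ring B, and C3 trans to both because the (E)-geometry of 10 is transferred, and since all three substituents are then equatorial a stepwise path should converge on the same isomer. The step needs regioselectivity (C–B carbon to C4, secured by the polarisation above), ring closure in preference to loss of boron (favoured by intramolecular O1 capture, the non-nucleophilic acid and molecular sieves), suppression of self-alkylation at ring A (excess 10, slow addition of 7) and site selectivity for O1 (the only free hydroxyl, every other oxygen being benzylated or a carbonate).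

Step 7
Reactants: 12 all-trans 3-boryl flavan on ring E
Product: 13 octa-O-benzyl 3-O-benzyloxycarbonyl target
Conditions: NaBO3·4H2O, THF/H2O, 0 °C to rt
Reagents that add atoms: sodium perborate (active form) [Na+].OO[B-](O)(O)O
Why: Oxidation of a secondary alkyl boronate with retention at carbon (hydroperoxide adds to boron, then C3 shifts from B to O), the same organoborane type that flav-2-ene hydroboration passes through; it should turn C3–B into the 3S hydroxyl trans to both aryl groups, and perborate is mild enough to spare the carbonate and the enolisable ring-F ketone.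

Step 8
Reactants: 13 octa-O-benzyl 3-O-benzyloxycarbonyl target
Product: 14 robinetinidol-(4α→2′)-dihydrorobinetin (CNP0310728.2)
Conditions: H2 (1 atm), Pd(OH)2 on carbon, THF/MeOH, rt
Reagents that add atoms: none
Why: Hydrogenolysis of the eight benzyl ethers and the benzyl carbonate (which then loses CO2); the ring-F ketone is a vinylogous ester and the benzylic O1–C2 bonds of rings C and F should cleave much more slowly than O-benzyl groups, so no stereocentre is affected.

**Compound list**

1 | (+)-dihydrorobinetin, (2R,3R)-3,7-dihydroxy-2-(3,4,5-trihydroxyphenyl)chroman-4-one | O=C1c2ccc(O)cc2O[C@H](c2cc(O)c(O)c(O)c2)[C@H]1O | starting material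
2 | (2R,3R)-7-(benzyloxy)-3-hydroxy-2-[3,4,5-tris(benzyloxy)phenyl]chroman-4-one | O=C1c2ccc(OCc3ccccc3)cc2O[C@H](c2cc(OCc3ccccc3)c(OCc3ccccc3)c(OCc3ccccc3)c2)[C@H]1O | intermediate
3 | benzyl (2R,3R)-7-(benzyloxy)-4-oxo-2-[3,4,5-tris(benzyloxy)phenyl]chroman-3-yl carbonate | O=C1c2ccc(OCc3ccccc3)cc2O[C@H](c2cc(OCc3ccccc3)c(OCc3ccccc3)c(OCc3ccccc3)c2)[C@H]1OC(=O)OCc1ccccc1 | intermediate
4 | benzyl (2R,3R)-7-(benzyloxy)-2-[3,4,5-tris(benzyloxy)-2-formylphenyl]-4-oxochroman-3-yl carbonate | O=C1c2ccc(OCc3ccccc3)cc2O[C@H](c2cc(OCc3ccccc3)c(OCc3ccccc3)c(OCc3ccccc3)c2C=O)[C@H]1OC(=O)OCc1ccccc1 | intermediate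
5 | 3-(benzyloxy)phenol | Oc1cccc(OCc2ccccc2)c1 | starting material
6 | benzyl (2R,3R)-7-(benzyloxy)-2-{3,4,5-tris(benzyloxy)-2-[7-(benzyloxy)-2-phenyl-4H-1,3,2-benzodioxaborin-4-yl]phenyl}-4-oxochroman-3-yl carbonate (both epimers at the borin C4) | O=C1c2ccc(OCc3ccccc3)cc2O[C@H](c2cc(OCc3ccccc3)c(OCc3ccccc3)c(OCc3ccccc3)c2C2OB(c3ccccc3)Oc3cc(OCc4ccccc4)ccc32)[C@H]1OC(=O)OCc1ccccc1 | intermediate
7 | benzyl (2R,3R)-7-(benzyloxy)-2-{3,4,5-tris(benzyloxy)-2-[(4-(benzyloxy)-2-hydroxyphenyl)(hydroxy)methyl]phenyl}-4-oxochroman-3-yl carbonate (both carbinol epimers) | O=C1c2ccc(OCc3ccccc3)cc2O[C@H](c2cc(OCc3ccccc3)c(OCc3ccccc3)c(OCc3ccccc3)c2C(O)c2ccc(OCc3ccccc3)cc2O)[C@H]1OC(=O)OCc1ccccc1 | intermediate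
8 | 3,4,5-tris(benzyloxy)benzaldehyde | O=Cc1cc(OCc2ccccc2)c(OCc2ccccc2)c(OCc2ccccc2)c1 | starting material
9 | bis(4,4,5,5-tetramethyl-1,3,2-dioxaborolan-2-yl)methane | CC1(C)OB(CB2OC(C)(C)C(C)(C)O2)OC1(C)C | starting material
10 | (E)-4,4,5,5-tetramethyl-2-{2-[3,4,5-tris(benzyloxy)phenyl]vinyl}-1,3,2-dioxaborolane | CC1(C)OB(/C=C/c2cc(OCc3ccccc3)c(OCc3ccccc3)c(OCc3ccccc3)c2)OC1(C)C | intermediate
11 | benzyl (2R,3R)-7-(benzyloxy)-2-{3,4,5-tris(benzyloxy)-2-[(4-(benzyloxy)-6-oxocyclohexa-2,4-dien-1-ylidene)methyl]phenyl}-4-oxochroman-3-yl carbonate (ortho-quinone methide) | O=C1c2ccc(OCc3ccccc3)cc2O[C@H](c2cc(OCc3ccccc3)c(OCc3ccccc3)c(OCc3ccccc3)c2C=C2C=CC(OCc3ccccc3)=CC2=O)[C@H]1OC(=O)OCc1ccccc1 | intermediate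
12 | benzyl (2R,3R)-7-(benzyloxy)-2-{3,4,5-tris(benzyloxy)-2-[(2S,3S,4S)-7-(benzyloxy)-3-(4,4,5,5-tetramethyl-1,3,2-dioxaborolan-2-yl)-2-(3,4,5-tris(benzyloxy)phenyl)chroman-4-yl]phenyl}-4-oxochroman-3-yl carbonate (ring C 2,3-trans-3,4-trans, all equatorial) | O=C1c2ccc(OCc3ccccc3)cc2O[C@H](c2cc(OCc3ccccc3)c(OCc3ccccc3)c(OCc3ccccc3)c2[C@@H]2c3ccc(OCc4ccccc4)cc3O[C@H](c3cc(OCc4ccccc4)c(OCc4ccccc4)c(OCc4ccccc4)c3)[C@H]2B2OC(C)(C)C(C)(C)O2)[C@H]1OC(=O)OCc1ccccc1 | intermediate
13 | benzyl (2R,3R)-7-(benzyloxy)-2-{3,4,5-tris(benzyloxy)-2-[(2R,3S,4S)-7-(benzyloxy)-3-hydroxy-2-(3,4,5-tris(benzyloxy)phenyl)chroman-4-yl]phenyl}-4-oxochroman-3-yl carbonate | O=C1c2ccc(OCc3ccccc3)cc2O[C@H](c2cc(OCc3ccccc3)c(OCc3ccccc3)c(OCc3ccccc3)c2[C@@H]2c3ccc(OCc4ccccc4)cc3O[C@H](c3cc(OCc4ccccc4)c(OCc4ccccc4)c(OCc4ccccc4)c3)[C@H]2O)[C@H]1OC(=O)OCc1ccccc1 | intermediate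
14 | (2R,3R)-2-{2-[(2R,3S,4S)-3,7-dihydroxy-2-(3,4,5-trihydroxyphenyl)chroman-4-yl]-3,4,5-trihydroxyphenyl}-3,7-dihydroxychroman-4-one | O=C1c2ccc(O)cc2O[C@H](c2cc(O)c(O)c(O)c2[C@@H]2c3ccc(O)cc3O[C@H](c3cc(O)c(O)c(O)c3)[C@H]2O)[C@H]1O | target

**Step count and risks**

Total step count: 8. Longest linear sequence: 7 steps (steps 1, 2, 3, 4, 6, 7, 8); step 5 is a one-step side branch.

Steps most likely to fail:

1. Step 6. After the C3–C4 bond forms, boron may be lost from the β-boryl cation, or from 12 by acid-promoted anti-elimination of O1 and boron, which would give alkenyl transfer instead of ring closure. The catalyst may also fail to control the C4 face, and the quinone methide may alkylate ring A of a second molecule. The fallback uses known chemistry, sets out from 7 and 10, and returns at 13. Boronate 10 is cleaved with NaIO4/NH4OAc in acetone/water and re-esterified with ethanol to diethyl (E)-{2-[3,4,5-tris(benzyloxy)phenyl]vinyl}boronate F1. Chiral-biphenol catalysis ((S)-3,3′-dibromo-1,1′-bi-2-naphthol, toluene) of the addition of F1 to the quinone methide from 7 transfers the alkenyl group to C4 and gives the (E)-1,1,3-triarylpropene phenol F2, with C4 set by the catalyst. Silylation (TBSCl, imidazole, DMF) gives the aryl silyl ether F3. Shi epoxidation with the L-fructose-derived ketone (KHSO5, K2CO3 buffer, MeCN/dimethoxymethane/water, 0 °C) gives the (2S,3S)-epoxide F4. HF·pyridine and then camphorsulfonic acid release the phenol, which opens the epoxide 6-endo at benzylic C2 with inversion to give 13, so O1–C2 is again the ring-closing bond.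

2. Step 3. The electrophile may attack ring D (C6 or C8) instead of the hindered ring-E position, and acid may remove benzyl groups. The fallback sets out from 3 and returns at 4. Bromination with N-bromosuccinimide (MeCN, 0 °C, no Lewis acid) gives the ring-E 2′-bromide F5, whose regiochemistry can be checked before going on. Stille coupling with tributyl(vinyl)stannane (Pd(P(t-Bu)3)2, CsF, dioxane) gives the 2′-vinyl compound F6. Lemieux–Johnson cleavage (OsO4 cat., NaIO4, 2,6-lutidine, dioxane/water) gives 4.

3. Step 4. Condensation at the di-ortho-substituted formyl group may be slow, and at reflux the adduct may ionise to the quinone methide and be consumed by a second phenol or oligomerise. The fallback sets out from 4 and 5 and returns at 7. Phenol 5 is deprotonated with EtMgBr (Et2O, then toluene) to bromomagnesium 3-(benzyloxy)phenoxide F7, which adds through its ortho carbon to the aldehyde of 4 at room temperature by a magnesium-chelated, acid-free pathway; NH4Cl work-up gives 7.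

**Further compounds**

F1 | step 6 | diethyl (E)-{2-[3,4,5-tris(benzyloxy)phenyl]vinyl}boronate | CCOB(OCC)/C=C/c1cc(OCc2ccccc2)c(OCc2ccccc2)c(OCc2ccccc2)c1
F2 | step 6 | benzyl (2R,3R)-7-(benzyloxy)-2-{3,4,5-tris(benzyloxy)-2-[(1S,2E)-1-(4-(benzyloxy)-2-hydroxyphenyl)-3-(3,4,5-tris(benzyloxy)phenyl)prop-2-en-1-yl]phenyl}-4-oxochroman-3-yl carbonate | O=C1c2ccc(OCc3ccccc3)cc2O[C@H](c2cc(OCc3ccccc3)c(OCc3ccccc3)c(OCc3ccccc3)c2[C@@H](/C=C/c2cc(OCc3ccccc3)c(OCc3ccccc3)c(OCc3ccccc3)c2)c2ccc(OCc3ccccc3)cc2O)[C@H]1OC(=O)OCc1ccccc1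
F3 | step 6 | tert-butyldimethylsilyl ether of F2 at the ring-A phenol | O=C1c2ccc(OCc3ccccc3)cc2O[C@H](c2cc(OCc3ccccc3)c(OCc3ccccc3)c(OCc3ccccc3)c2[C@@H](/C=C/c2cc(OCc3ccccc3)c(OCc3ccccc3)c(OCc3ccccc3)c2)c2ccc(OCc3ccccc3)cc2O[Si](C)(C)C(C)(C)C)[C@H]1OC(=O)OCc1ccccc1
F4 | step 6 | (2S,3S)-trans-epoxide of F3 (oxirane carbons are the future C2 and C3; triarylmethine carbon S) | O=C1c2ccc(OCc3ccccc3)cc2O[C@H](c2cc(OCc3ccccc3)c(OCc3ccccc3)c(OCc3ccccc3)c2[C@@H]([C@@H]2O[C@H]2c2cc(OCc3ccccc3)c(OCc3ccccc3)c(OCc3ccccc3)c2)c2ccc(OCc3ccccc3)cc2O[Si](C)(C)C(C)(C)C)[C@H]1OC(=O)OCc1ccccc1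
F5 | step 3 | benzyl (2R,3R)-7-(benzyloxy)-2-[3,4,5-tris(benzyloxy)-2-bromophenyl]-4-oxochroman-3-yl carbonate | O=C1c2ccc(OCc3ccccc3)cc2O[C@H](c2cc(OCc3ccccc3)c(OCc3ccccc3)c(OCc3ccccc3)c2Br)[C@H]1OC(=O)OCc1ccccc1
F6 | step 3 | benzyl (2R,3R)-7-(benzyloxy)-2-[3,4,5-tris(benzyloxy)-2-vinylphenyl]-4-oxochroman-3-yl carbonate | O=C1c2ccc(OCc3ccccc3)cc2O[C@H](c2cc(OCc3ccccc3)c(OCc3ccccc3)c(OCc3ccccc3)c2C=C)[C@H]1OC(=O)OCc1ccccc1
F7 | step 4 | bromomagnesium 3-(benzyloxy)phenoxide | Br[Mg]Oc1cccc(OCc2ccccc2)c1
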